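**Retrosynthetic overview**
1. The Cα–Cβ linker is cut by Julia–Kocienski olefination of azulenylmethyl sulfone 15 with epoxy aldehyde 29. H-6 of the right half then comes from palladium/formate hydrogenolysis of the alkenyl oxirane, followed by diimide reduction and desilylation.
2. Left half: Cα by methylenation/hydroboration of the C5 ketone, the C1 carbinol by Mukaiyama hydration, and the seven-membered ring by one-carbon expansion of the cyclohexene ring of cis-hydrindane 5 (Diels–Alder adduct of cyclopentenone and a 2-silyloxy diene).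
3. Enabling feature: with C5 as a carbonyl, the segment C4(Me2)–C5–C6(Me)=C7H–C8H2 of the seven-membered ring is a 2-methylcyclohept-2-enone. That is what results when a C–CH3 unit is inserted into the silyl enol ether double bond of a 4,4-dimethylcyclohexene whose cis ring fusion (C3a/C8a) and quaternary C4 the Diels–Alder reaction has already set.
4. Right half: oxepane by 7-endo epoxide opening on a desymmetrized 2,2-disubstituted cyclohexane-1,3-dione; C6/C7 through Sharpless epoxidation of the tetrasubstituted allylic alcohol 27.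
5. Ring order: left, cyclopentane (from cyclopentenone) → cyclohexene (Diels–Alder) → cycloheptenone (expansion); right, cyclohexane (from the dione) → oxepane.

Key step: step 4

Remark: azulene locants (C1–C8a) are used for the left bicycle, 1-benzoxepine locants (O1–C9a) for the right one, and Cα/Cβ for the linker carbons (Cα on azulene C5). The senses of induction of the oxazaborolidine catalysts in steps 2 and 13 are assumed from their usual models; the enantiomeric catalyst is used if a sense proves opposite.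

**Left half**

Step 1
Reactants: 1 4-methylpent-1-en-3-one
Product: 2 tert-butyl(dimethyl)[(4-methylpenta-1,3-dien-3-yl)oxy]silane
Conditions: TBSOTf, Et3N, CH2Cl2, 0 °C
Reagents that add atoms: tert-butyldimethylsilyl trifluoromethanesulfonate, CC(C)(C)[Si](C)(C)OS(=O)(=O)C(F)(F)F
Why: Silyl enol ether formation (soft enolization) can only occur at the isopropyl methine, the sole enolizable position, and gives the 2-silyloxy diene whose nucleophilic terminus is the CMe2 carbon; no stereocentre is formed.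

Step 2
Reactants: 2 tert-butyl(dimethyl)[(4-methylpenta-1,3-dien-3-yl)oxy]silane; 3 cyclopent-2-en-1-one
Product: 4 (3aS,7aS)-5-(tert-butyldimethylsilyloxy)-4,4-dimethyl-2,3,3a,4,7,7a-hexahydro-1H-inden-1-one
Conditions: (S)-3,3-diphenyl-1-(o-tolyl)tetrahydro-1H,3H-pyrrolo[1,2-c][1,3,2]oxazaborole (10 mol %), AlBr3 (8 mol %), CH2Cl2, −78 → −40 °C
Reagents that add atoms: none
Why: Chiral-Lewis-acid-catalysed Diels–Alder reaction: the CMe2 terminus (enol-ether β-carbon) bonds to the enone β-carbon so that the gem-dimethyl carbon becomes C4 next to C3a, suprafacial addition to the cyclic dienophile makes the ring fusion cis, the AlBr3-activated oxazaborolidine shields one enone face to give (3aS,7aS), and the silyl enol ether is left regiodefined at C5=C6 for step 4.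

Step 3
Reactants: 4 (3aS,7aS)-5-(tert-butyldimethylsilyloxy)-4,4-dimethyl-2,3,3a,4,7,7a-hexahydro-1H-inden-1-one
Product: 5 tert-butyl{[(3aS,7aS)-4,4-dimethyl-1-methylidene-2,3,3a,4,7,7a-hexahydro-1H-inden-5-yl]oxy}dimethylsilane
Conditions: Ph3PCH3Br, KOtBu, THF, 0 °C → rt
Reagents that add atoms: methyltriphenylphosphonium bromide, C[P+](c1ccccc1)(c1ccccc1)c1ccccc1.[Br-]
Why: Wittig methylenation of the only ketone removes the carbonyl that would react with the carbenoid of step 4 and brings in the carbon of the future C1 methyl; the silyl enol ether is inert to the ylide and the cis fusion at the epimerizable C7a is the preferred one.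

Step 4
Reactants: 5 tert-butyl{[(3aS,7aS)-4,4-dimethyl-1-methylidene-2,3,3a,4,7,7a-hexahydro-1H-inden-5-yl]oxy}dimethylsilane
Product: 7 (3aS,8aS)-4,4,6-trimethyl-1-methylidene-2,3,3a,4,8,8a-hexahydroazulen-5(1H)-one, via chlorocyclopropane 6 (not isolated)
Conditions: CH3CHCl2, n-BuLi, Et2O, −40 → −20 °C; then toluene, 100 °C
Reagents that add atoms: 1,1-dichloroethane, CC(Cl)Cl
Why: n-BuLi deprotonates 1,1-dichloroethane and the carbenoid (or the chloro(methyl)carbene formed from it by α-elimination) adds in a concerted [2+1] cheletropic step to the most electron-rich double bond of 5, the C5=C6 silyl enol ether (indene locants), closing the cyclopropane of 6; on heating, the C–Cl bond ionizes with concerted disrotatory opening of the former C5–C6 bond (cyclopropyl to allyl cation, pushed by the silyloxy oxygen) and chloride takes the silyl group, so that the six-membered ring becomes the seven-membered ring with the new carbon and its methyl (azulene C6) inserted between the carbonyl carbon C5 and the vinylic C7. The closest known reaction type is the one-carbon ring homologation of cycloalkanone silyl enol ethers with halocarbenes to 2-halo- or 2-methylcycloalk-2-enones. The only ring closed is the transient three-membered ring (intermolecular [2+1] cycloaddition), and the cycloheptenone arises from the cyclohexene by fragmentation of that bicyclo[4.1.0] unit, not by a ring closure. No stereocentre of 7 is made in this step: the cyclopropane stereocentres disappear on opening, and C3a and C8a from step 2 are remote and not epimerizable under these conditions. The step needs chemoselectivity for the enol ether over the 1,1-disubstituted exocyclic alkene, which the far higher nucleophilicity of the oxygen-substituted double bond and a limiting amount of carbenoid should provide, and it needs the adduct with chlorine endo and methyl exo (the sterically preferred one), since only that epimer can open disrotatorily to a cis-cycloheptenyl cation. The position of carbonyl, methyl and double bond in 7 is dictated by the enol ether regiochemistry inherited from the Diels–Alder step.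

Step 5
Reactants: 7 (3aS,8aS)-4,4,6-trimethyl-1-methylidene-2,3,3a,4,8,8a-hexahydroazulen-5(1H)-one
Product: 9 (1S,3aS,8aS)-1-hydroxy-1,4,4,6-tetramethyl-2,3,3a,4,8,8a-hexahydroazulen-5(1H)-one, via hydroperoxide 8 (not isolated)
Conditions: Co(acac)2 (20 mol %), PhSiH3, O2 (1 atm), THF, rt; then PPh3
Reagents that add atoms: dioxygen, O=O
Why: Mukaiyama hydration (cobalt hydride hydrogen-atom transfer, Markovnikov) should hydrate the electron-rich 1,1-disubstituted exocyclic alkene in preference to the α-methyl enone, and the tertiary C1 radical should take up O2 on the convex face, anti to the C8 methylene on the neighbouring C8a, so that OH ends cis to H-8a and H-3a (1S); PPh3 reduces the hydroperoxide.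

Step 6
Reactants: 9 (1S,3aS,8aS)-1-hydroxy-1,4,4,6-tetramethyl-2,3,3a,4,8,8a-hexahydroazulen-5(1H)-one
Product: 10 (1S,3aS,8aS)-1,4,4,6-tetramethyl-1-(triethylsilyloxy)-2,3,3a,4,8,8a-hexahydroazulen-5(1H)-one
Conditions: TESOTf, 2,6-lutidine, CH2Cl2, −78 → 0 °C
Reagents that add atoms: triethylsilyl trifluoromethanesulfonate, CC[Si](CC)(CC)OS(=O)(=O)C(F)(F)F
Why: Silyl ether protection of the tertiary alcohol keeps the alkoxide out of the strongly basic steps 7 and 23; no stereocentre is touched.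

Step 7
Reactants: 10 (1S,3aS,8aS)-1,4,4,6-tetramethyl-1-(triethylsilyloxy)-2,3,3a,4,8,8a-hexahydroazulen-5(1H)-one
Product: 11 triethyl{[(1S,3aS,8aS)-1,4,4,6-tetramethyl-5-methylidene-1,2,3,3a,4,5,8,8a-octahydroazulen-1-yl]oxy}silane
Conditions: Ph3PCH3Br, KOtBu, toluene, 90 °C
Reagents that add atoms: methyltriphenylphosphonium bromide, C[P+](c1ccccc1)(c1ccccc1)c1ccccc1.[Br-]
Why: Wittig methylenation under forcing conditions (KOtBu, hot toluene) is the standard way to olefinate hindered ketones; C5 has no α-hydrogen (C4 quaternary, C6 sp2), so 1,2-addition of the ylide is expected and gives the exocyclic methylene that becomes Cα.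

Step 8
Reactants: 11 triethyl{[(1S,3aS,8aS)-1,4,4,6-tetramethyl-5-methylidene-1,2,3,3a,4,5,8,8a-octahydroazulen-1-yl]oxy}silane
Product: 13 [(1S,3aS,5R,8aS)-1,4,4,6-tetramethyl-1-(triethylsilyloxy)-1,2,3,3a,4,5,8,8a-octahydroazulen-5-yl]methanol, via alkylborane 12 (not isolated)
Conditions: 9-BBN, THF, 0 °C → rt; then NaOH, H2O2, 0 °C
Reagents that add atoms: hydrogen peroxide, OO
Why: Hydroboration–oxidation: 9-BBN should add only to the 1,1-disubstituted terminus of the diene with boron on Cα and should approach C5 on the convex face (syn to H-3a/H-8a, anti to the pseudo-axial C4 methyl), delivering H-5 cis to H-3a (5R); the C–B bond is oxidized with retention.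

Step 9
Reactants: 13 [(1S,3aS,5R,8aS)-1,4,4,6-tetramethyl-1-(triethylsilyloxy)-1,2,3,3a,4,5,8,8a-octahydroazulen-5-yl]methanol
Product: 14 5-({[(1S,3aS,5R,8aS)-1,4,4,6-tetramethyl-1-(triethylsilyloxy)-1,2,3,3a,4,5,8,8a-octahydroazulen-5-yl]methyl}sulfanyl)-1-phenyl-1H-tetrazole
Conditions: 1-phenyl-1H-tetrazole-5-thiol, PPh3, DIAD, THF, 0 °C → rt
Reagents that add atoms: 1-phenyl-1H-tetrazole-5-thiol, Sc1nnnn1-c1ccccc1
Why: Mitsunobu thioetherification of the primary alcohol with the acidic tetrazole thiol; the silyl ether and the stereocentres are untouched.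

Step 10
Reactants: 14 5-({[(1S,3aS,5R,8aS)-1,4,4,6-tetramethyl-1-(triethylsilyloxy)-1,2,3,3a,4,5,8,8a-octahydroazulen-5-yl]methyl}sulfanyl)-1-phenyl-1H-tetrazole
Product: 15 5-({[(1S,3aS,5R,8aS)-1,4,4,6-tetramethyl-1-(triethylsilyloxy)-1,2,3,3a,4,5,8,8a-octahydroazulen-5-yl]methyl}sulfonyl)-1-phenyl-1H-tetrazole
Conditions: (NH4)6Mo7O24·4H2O (10 mol %), H2O2 (30 %), EtOH, 0 °C → rt
Reagents that add atoms: hydrogen peroxide, OO
Why: Molybdate-catalysed peroxide oxidation of the sulfide to the sulfone is chemoselective over the trisubstituted alkene and gives the Julia–Kocienski partner.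

**Right half**

Step 11
Reactants: 16 2-methylcyclohexane-1,3-dione; 17 prop-2-enal
Product: 18 3-(1-methyl-2,6-dioxocyclohexyl)propanal
Conditions: H2O, rt
Reagents that add atoms: none
Why: Michael addition of the cyclic 1,3-dione to acrolein creates the quaternary carbon (future C5a) under conditions too mild for ring cleavage.

Step 12
Reactants: 18 3-(1-methyl-2,6-dioxocyclohexyl)propanal
Product: 19 2-methyl-2-(4-methylpent-3-en-1-yl)cyclohexane-1,3-dione
Conditions: i-PrPPh3I, n-BuLi, THF, 0 °C; then 18, −78 → 0 °C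
Reagents that add atoms: isopropyltriphenylphosphonium iodide, CC(C)[P+](c1ccccc1)(c1ccccc1)c1ccccc1.[I-]
Why: Wittig olefination with the non-stabilized isopropylidene ylide is chemoselective for the aldehyde over the two hindered ketones at low temperature; no stereocentre is formed.

Step 13
Reactants: 19 2-methyl-2-(4-methylpent-3-en-1-yl)cyclohexane-1,3-dione
Product: 20 (2R,3R)-3-hydroxy-2-methyl-2-(4-methylpent-3-en-1-yl)cyclohexan-1-one
Conditions: (S)-1-methyl-3,3-diphenyltetrahydro-1H,3H-pyrrolo[1,2-c][1,3,2]oxazaborole (20 mol %), catecholborane, toluene, −78 °C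
Reagents that add atoms: none
Why: Corey–Bakshi–Shibata reduction used as an enantiotopic-group-selective desymmetrization: the oxazaborolidine delivers hydride to one carbonyl to give the (R)-carbinol, approach anti to the larger homoprenyl substituent places OH cis to that chain ((2R,3R)), and catecholborane at −78 °C leaves the alkene alone.

Step 14
Reactants: 20 (2R,3R)-3-hydroxy-2-methyl-2-(4-methylpent-3-en-1-yl)cyclohexan-1-one
Product: 21 (2R,3R)-2-{2-[(2S)-3,3-dimethyloxiran-2-yl]ethyl}-3-hydroxy-2-methylcyclohexan-1-one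
Conditions: L-fructose-derived Shi ketone (30 mol %), Oxone, K2CO3, Bu4NHSO4, MeCN/dimethoxymethane/aqueous buffer (pH 10.5), 0 °C
Reagents that add atoms: potassium peroxymonosulfate, [K+].[O-]S(=O)(=O)OO
Why: Shi asymmetric epoxidation (chiral dioxirane, spiro transition state) epoxidizes the trisubstituted alkene under reagent control to the (S)-configured oxirane CH (future C3); the buffered, cold conditions should spare the β-hydroxy ketone.

Step 15
Reactants: 21 (2R,3R)-2-{2-[(2S)-3,3-dimethyloxiran-2-yl]ethyl}-3-hydroxy-2-methylcyclohexan-1-one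
Product: 22 (3S,5aR,9aR)-3-hydroxy-2,2,5a-trimethyloctahydro-1-benzoxepin-6(2H)-one
Conditions: camphorsulfonic acid (10 mol %), CH2Cl2, 0 °C
Reagents that add atoms: none
Why: Acid-catalysed intramolecular epoxide opening (7-endo-tet): protonation directs the ring hydroxyl to the tertiary oxirane carbon, which carries more positive charge, closing the oxepane with retention at C3 (its C–O bond is not broken) and with a cis ring fusion because OH and chain are cis on the cyclohexanone.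

Step 16
Reactants: 22 (3S,5aR,9aR)-3-hydroxy-2,2,5a-trimethyloctahydro-1-benzoxepin-6(2H)-one
Product: 23 (3S,5aR,9aR)-3-(tert-butyldimethylsilyloxy)-2,2,5a-trimethyloctahydro-1-benzoxepin-6(2H)-one
Conditions: TBSOTf, 2,6-lutidine, CH2Cl2, 0 °C
Reagents that add atoms: tert-butyldimethylsilyl trifluoromethanesulfonate, CC(C)(C)[Si](C)(C)OS(=O)(=O)C(F)(F)F
Why: Silyl ether protection of the secondary alcohol before enolate chemistry; no stereocentre is touched.

Step 17
Reactants: 23 (3S,5aR,9aR)-3-(tert-butyldimethylsilyloxy)-2,2,5a-trimethyloctahydro-1-benzoxepin-6(2H)-one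
Product: 24 (3S,5aR,9aR)-3-(tert-butyldimethylsilyloxy)-2,2,5a,7-tetramethyloctahydro-1-benzoxepin-6(2H)-one
Conditions: LDA, THF, −78 °C; MeI, −78 → 0 °C
Reagents that add atoms: iodomethane, CI
Why: Enolate alkylation: only C7 is enolizable (C5a is quaternary), so the methyl goes regiospecifically to C7; its configuration is irrelevant because C7 becomes sp2 in step 18.

Step 18
Reactants: 24 (3S,5aR,9aR)-3-(tert-butyldimethylsilyloxy)-2,2,5a,7-tetramethyloctahydro-1-benzoxepin-6(2H)-one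
Product: 25 (3S,5aR,9aR)-3-(tert-butyldimethylsilyloxy)-2,2,5a,7-tetramethyl-2,3,4,5,5a,8,9,9a-octahydro-1-benzoxepin-6-yl trifluoromethanesulfonate
Conditions: KHMDS, THF, −78 °C; PhNTf2, −78 → 0 °C
Reagents that add atoms: N-phenylbis(trifluoromethanesulfonimide), O=S(=O)(N(c1ccccc1)S(=O)(=O)C(F)(F)F)C(F)(F)F
Why: Enol triflate formation from the only possible enolate gives the tetrasubstituted C6=C7 triflate regiospecifically.

Step 19
Reactants: 25 (3S,5aR,9aR)-3-(tert-butyldimethylsilyloxy)-2,2,5a,7-tetramethyl-2,3,4,5,5a,8,9,9a-octahydro-1-benzoxepin-6-yl trifluoromethanesulfonate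
Product: 26 methyl (3S,5aS,9aR)-3-(tert-butyldimethylsilyloxy)-2,2,5a,7-tetramethyl-2,3,4,5,5a,8,9,9a-octahydro-1-benzoxepine-6-carboxylate
Conditions: Pd(OAc)2 (10 mol %), dppf, CO (1 atm), MeOH, Et3N, DMF, 70 °C
Reagents that add atoms: carbon monoxide, [C-]#[O+]; methanol, CO
Why: Palladium-catalysed methoxycarbonylation of the vinyl triflate (oxidative addition, CO insertion, methanolysis), a reaction that tolerates hindered cyclohexenyl triflates of this β-cyclogeranyl type, installs Cβ on C6.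

Step 20
Reactants: 26 methyl (3S,5aS,9aR)-3-(tert-butyldimethylsilyloxy)-2,2,5a,7-tetramethyl-2,3,4,5,5a,8,9,9a-octahydro-1-benzoxepine-6-carboxylate
Product: 27 [(3S,5aS,9aR)-3-(tert-butyldimethylsilyloxy)-2,2,5a,7-tetramethyl-2,3,4,5,5a,8,9,9a-octahydro-1-benzoxepin-6-yl]methanol
Conditions: DIBAL-H, CH2Cl2, −78 °C
Reagents that add atoms: none
Why: DIBAL-H reduction of the conjugated ester (1,2-reduction) gives the allylic alcohol needed for the directed epoxidation.

Step 21
Reactants: 27 [(3S,5aS,9aR)-3-(tert-butyldimethylsilyloxy)-2,2,5a,7-tetramethyl-2,3,4,5,5a,8,9,9a-octahydro-1-benzoxepin-6-yl]methanol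
Product: 28 [(3S,5aR,6R,7R,9aR)-3-(tert-butyldimethylsilyloxy)-6,7-epoxy-2,2,5a,7-tetramethyldecahydro-1-benzoxepin-6-yl]methanol
Conditions: Ti(OiPr)4, D-(−)-diisopropyl tartrate, t-BuOOH, 4 Å molecular sieves, CH2Cl2, −20 °C
Reagents that add atoms: tert-butyl hydroperoxide, CC(C)(C)OO
Why: Sharpless asymmetric epoxidation: with the hydroxymethyl group drawn at the lower right the D-(−)-tartrate complex delivers oxygen from the upper face, here the face of the C5a methyl and anti to O1/C5 of the oxepane, which fixes C6 and C7 together under reagent control.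

Step 22
Reactants: 28 [(3S,5aR,6R,7R,9aR)-3-(tert-butyldimethylsilyloxy)-6,7-epoxy-2,2,5a,7-tetramethyldecahydro-1-benzoxepin-6-yl]methanol
Product: 29 (3S,5aR,6S,7R,9aR)-3-(tert-butyldimethylsilyloxy)-6,7-epoxy-2,2,5a,7-tetramethyldecahydro-1-benzoxepine-6-carbaldehyde
Conditions: Dess–Martin periodinane, NaHCO3, CH2Cl2, 0 °C → rt
Reagents that add atoms: none
Why: Dess–Martin oxidation of the primary epoxy alcohol gives the non-enolizable α,β-epoxy aldehyde and leaves the oxirane intact under buffered conditions.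

**Union and end game**

Step 23
Reactants: 15 5-({[(1S,3aS,5R,8aS)-1,4,4,6-tetramethyl-1-(triethylsilyloxy)-1,2,3,3a,4,5,8,8a-octahydroazulen-5-yl]methyl}sulfonyl)-1-phenyl-1H-tetrazole; 29 (3S,5aR,6S,7R,9aR)-3-(tert-butyldimethylsilyloxy)-6,7-epoxy-2,2,5a,7-tetramethyldecahydro-1-benzoxepine-6-carbaldehyde
Product: 30 (E)-1-[(1S,3aS,5R,8aS)-1,4,4,6-tetramethyl-1-(triethylsilyloxy)-1,2,3,3a,4,5,8,8a-octahydroazulen-5-yl]-2-[(3S,5aR,6S,7R,9aR)-3-(tert-butyldimethylsilyloxy)-6,7-epoxy-2,2,5a,7-tetramethyldecahydro-1-benzoxepin-6-yl]ethene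
Conditions: 15, KHMDS, DME, −60 °C; then 29, −60 °C → rt
Reagents that add atoms: none
Why: Julia–Kocienski olefination: the metalated sulfone adds to the non-enolizable aldehyde and Smiles rearrangement with loss of SO2 and tetrazolone gives the (E)-alkene, joining the halves at Cα=Cβ; no stereocentre is affected.

Step 24
Reactants: 30 (E)-1-[(1S,3aS,5R,8aS)-1,4,4,6-tetramethyl-1-(triethylsilyloxy)-1,2,3,3a,4,5,8,8a-octahydroazulen-5-yl]-2-[(3S,5aR,6S,7R,9aR)-3-(tert-butyldimethylsilyloxy)-6,7-epoxy-2,2,5a,7-tetramethyldecahydro-1-benzoxepin-6-yl]ethene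
Product: 31 (3S,5aS,6S,7R,9aR)-3-(tert-butyldimethylsilyloxy)-2,2,5a,7-tetramethyl-6-{(E)-2-[(1S,3aS,5R,8aS)-1,4,4,6-tetramethyl-1-(triethylsilyloxy)-1,2,3,3a,4,5,8,8a-octahydroazulen-5-yl]ethenyl}decahydro-1-benzoxepin-7-ol
Conditions: Pd2(dba)3·CHCl3 (5 mol %), PBu3 (10 mol %), HCO2H, Et3N, 1,4-dioxane, rt
Reagents that add atoms: none
Why: Tsuji-type palladium-catalysed formate hydrogenolysis of the alkenyl oxirane: zerovalent palladium ionizes the allylic C6–O bond with inversion and the formate-derived hydride passes from palladium to the more substituted allyl terminus C6, on the face opposite to the departed oxygen, giving H-6 trans to the C7 hydroxyl ((6S,7R)) and leaving the (E)-alkene.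

Step 25
Reactants: 31 (3S,5aS,6S,7R,9aR)-3-(tert-butyldimethylsilyloxy)-2,2,5a,7-tetramethyl-6-{(E)-2-[(1S,3aS,5R,8aS)-1,4,4,6-tetramethyl-1-(triethylsilyloxy)-1,2,3,3a,4,5,8,8a-octahydroazulen-5-yl]ethenyl}decahydro-1-benzoxepin-7-ol
Product: 32 (3S,5aS,6S,7R,9aR)-3-(tert-butyldimethylsilyloxy)-2,2,5a,7-tetramethyl-6-{2-[(1S,3aS,5R,8aS)-1,4,4,6-tetramethyl-1-(triethylsilyloxy)-1,2,3,3a,4,5,8,8a-octahydroazulen-5-yl]ethyl}decahydro-1-benzoxepin-7-ol
Conditions: 2-nitrobenzenesulfonylhydrazide, Et3N, CH2Cl2, rt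
Reagents that add atoms: none
Why: Diimide reduction saturates the 1,2-disubstituted alkene much faster than the trisubstituted ring alkene and does not touch silyl ethers; no stereocentre is affected.

Step 26
Reactants: 32 (3S,5aS,6S,7R,9aR)-3-(tert-butyldimethylsilyloxy)-2,2,5a,7-tetramethyl-6-{2-[(1S,3aS,5R,8aS)-1,4,4,6-tetramethyl-1-(triethylsilyloxy)-1,2,3,3a,4,5,8,8a-octahydroazulen-5-yl]ethyl}decahydro-1-benzoxepin-7-ol
Product: 33 (3S,5aS,6S,7R,9aR)-6-{2-[(1S,3aS,5R,8aS)-1-hydroxy-1,4,4,6-tetramethyl-1,2,3,3a,4,5,8,8a-octahydroazulen-5-yl]ethyl}-2,2,5a,7-tetramethyldecahydro-1-benzoxepine-3,7-diol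
Conditions: TBAF, THF, 50 °C
Reagents that add atoms: none
Why: Fluoride-mediated desilylation removes both silyl ethers and gives the target; no stereocentre is touched.

**Compound list**
1 | 4-methylpent-1-en-3-one | CC(C)C(=O)C=C | starting material
2 | tert-butyl(dimethyl)[(4-methylpenta-1,3-dien-3-yl)oxy]silane | CC(C)=C(O[Si](C)(C)C(C)(C)C)C=C | intermediate
3 | cyclopent-2-en-1-one | O=C1CCC=C1 | starting material
4 | (3aS,7aS)-5-(tert-butyldimethylsilyloxy)-4,4-dimethyl-2,3,3a,4,7,7a-hexahydro-1H-inden-1-one | CC(C)(C)[Si](C)(C)OC1=CC[C@H]2[C@H](CCC2=O)C1(C)C | intermediate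
5 | tert-butyl{[(3aS,7aS)-4,4-dimethyl-1-methylidene-2,3,3a,4,7,7a-hexahydro-1H-inden-5-yl]oxy}dimethylsilane | CC(C)(C)[Si](C)(C)OC1=CC[C@H]2[C@H](CCC2=C)C1(C)C | intermediate
6 | chloro(methyl)cyclopropane adduct of 5 across C5–C6 (mixture of epimers at the three cyclopropane carbons) | CC1(Cl)C2C[C@H]3[C@H](CCC3=C)C(C)(C)C12O[Si](C)(C)C(C)(C)C | intermediate
7 | (3aS,8aS)-4,4,6-trimethyl-1-methylidene-2,3,3a,4,8,8a-hexahydroazulen-5(1H)-one | CC1=CC[C@H]2[C@H](CCC2=C)C(C)(C)C1=O | intermediate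
8 | (1S,3aS,8aS)-1-hydroperoxy-1,4,4,6-tetramethyl-2,3,3a,4,8,8a-hexahydroazulen-5(1H)-one | CC1=CC[C@H]2[C@H](CC[C@]2(C)OO)C(C)(C)C1=O | intermediate
9 | (1S,3aS,8aS)-1-hydroxy-1,4,4,6-tetramethyl-2,3,3a,4,8,8a-hexahydroazulen-5(1H)-one | CC1=CC[C@H]2[C@H](CC[C@]2(C)O)C(C)(C)C1=O | intermediate
10 | (1S,3aS,8aS)-1,4,4,6-tetramethyl-1-(triethylsilyloxy)-2,3,3a,4,8,8a-hexahydroazulen-5(1H)-one | CC1=CC[C@H]2[C@H](CC[C@]2(C)O[Si](CC)(CC)CC)C(C)(C)C1=O | intermediate
11 | triethyl{[(1S,3aS,8aS)-1,4,4,6-tetramethyl-5-methylidene-1,2,3,3a,4,5,8,8a-octahydroazulen-1-yl]oxy}silane | CC1=CC[C@H]2[C@H](CC[C@]2(C)O[Si](CC)(CC)CC)C(C)(C)C1=C | intermediate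
12 | 9-{[(1S,3aS,5R,8aS)-1,4,4,6-tetramethyl-1-(triethylsilyloxy)-1,2,3,3a,4,5,8,8a-octahydroazulen-5-yl]methyl}-9-borabicyclo[3.3.1]nonane | CC1=CC[C@H]2[C@H](CC[C@]2(C)O[Si](CC)(CC)CC)C(C)(C)[C@@H]1CB1C2CCCC1CCC2 | intermediate
13 | [(1S,3aS,5R,8aS)-1,4,4,6-tetramethyl-1-(triethylsilyloxy)-1,2,3,3a,4,5,8,8a-octahydroazulen-5-yl]methanol | CC1=CC[C@H]2[C@H](CC[C@]2(C)O[Si](CC)(CC)CC)C(C)(C)[C@@H]1CO | intermediate
14 | 5-({[(1S,3aS,5R,8aS)-1,4,4,6-tetramethyl-1-(triethylsilyloxy)-1,2,3,3a,4,5,8,8a-octahydroazulen-5-yl]methyl}sulfanyl)-1-phenyl-1H-tetrazole | CC1=CC[C@H]2[C@H](CC[C@]2(C)O[Si](CC)(CC)CC)C(C)(C)[C@@H]1CSc1nnnn1-c1ccccc1 | intermediate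
15 | 5-({[(1S,3aS,5R,8aS)-1,4,4,6-tetramethyl-1-(triethylsilyloxy)-1,2,3,3a,4,5,8,8a-octahydroazulen-5-yl]methyl}sulfonyl)-1-phenyl-1H-tetrazole | CC1=CC[C@H]2[C@H](CC[C@]2(C)O[Si](CC)(CC)CC)C(C)(C)[C@@H]1CS(=O)(=O)c1nnnn1-c1ccccc1 | intermediate
16 | 2-methylcyclohexane-1,3-dione | CC1C(=O)CCCC1=O | starting material
17 | prop-2-enal | C=CC=O | starting material
18 | 3-(1-methyl-2,6-dioxocyclohexyl)propanal | CC1(CCC=O)C(=O)CCCC1=O | intermediate
19 | 2-methyl-2-(4-methylpent-3-en-1-yl)cyclohexane-1,3-dione | CC(C)=CCCC1(C)C(=O)CCCC1=O | intermediate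
20 | (2R,3R)-3-hydroxy-2-methyl-2-(4-methylpent-3-en-1-yl)cyclohexan-1-one | O=C1CCC[C@@H](O)[C@@]1(C)CCC=C(C)C | intermediate
21 | (2R,3R)-2-{2-[(2S)-3,3-dimethyloxiran-2-yl]ethyl}-3-hydroxy-2-methylcyclohexan-1-one | O=C1CCC[C@@H](O)[C@@]1(C)CC[C@@H]1OC1(C)C | intermediate
22 | (3S,5aR,9aR)-3-hydroxy-2,2,5a-trimethyloctahydro-1-benzoxepin-6(2H)-one | O=C1[C@]2(C)CC[C@H](O)C(C)(C)O[C@@H]2CCC1 | intermediate
23 | (3S,5aR,9aR)-3-(tert-butyldimethylsilyloxy)-2,2,5a-trimethyloctahydro-1-benzoxepin-6(2H)-one | O=C1[C@]2(C)CC[C@H](O[Si](C)(C)C(C)(C)C)C(C)(C)O[C@@H]2CCC1 | intermediate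
24 | (3S,5aR,9aR)-3-(tert-butyldimethylsilyloxy)-2,2,5a,7-tetramethyloctahydro-1-benzoxepin-6(2H)-one (both C7 epimers) | O=C1[C@]2(C)CC[C@H](O[Si](C)(C)C(C)(C)C)C(C)(C)O[C@@H]2CCC1C | intermediate
25 | (3S,5aR,9aR)-3-(tert-butyldimethylsilyloxy)-2,2,5a,7-tetramethyl-2,3,4,5,5a,8,9,9a-octahydro-1-benzoxepin-6-yl trifluoromethanesulfonate | CC1=C(OS(=O)(=O)C(F)(F)F)[C@]2(C)CC[C@H](O[Si](C)(C)C(C)(C)C)C(C)(C)O[C@@H]2CC1 | intermediate
26 | methyl (3S,5aS,9aR)-3-(tert-butyldimethylsilyloxy)-2,2,5a,7-tetramethyl-2,3,4,5,5a,8,9,9a-octahydro-1-benzoxepine-6-carboxylate | CC1=C(C(=O)OC)[C@]2(C)CC[C@H](O[Si](C)(C)C(C)(C)C)C(C)(C)O[C@@H]2CC1 | intermediate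
27 | [(3S,5aS,9aR)-3-(tert-butyldimethylsilyloxy)-2,2,5a,7-tetramethyl-2,3,4,5,5a,8,9,9a-octahydro-1-benzoxepin-6-yl]methanol | CC1=C(CO)[C@]2(C)CC[C@H](O[Si](C)(C)C(C)(C)C)C(C)(C)O[C@@H]2CC1 | intermediate
28 | [(3S,5aR,6R,7R,9aR)-3-(tert-butyldimethylsilyloxy)-6,7-epoxy-2,2,5a,7-tetramethyldecahydro-1-benzoxepin-6-yl]methanol (oxirane oxygen cis to the C5a methyl) | OC[C@]13[C@]2(C)CC[C@H](O[Si](C)(C)C(C)(C)C)C(C)(C)O[C@@H]2CC[C@@]1(C)O3 | intermediate
29 | (3S,5aR,6S,7R,9aR)-3-(tert-butyldimethylsilyloxy)-6,7-epoxy-2,2,5a,7-tetramethyldecahydro-1-benzoxepine-6-carbaldehyde | O=C[C@]13[C@]2(C)CC[C@H](O[Si](C)(C)C(C)(C)C)C(C)(C)O[C@@H]2CC[C@@]1(C)O3 | intermediate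
30 | (E)-1-[(1S,3aS,5R,8aS)-1,4,4,6-tetramethyl-1-(triethylsilyloxy)-1,2,3,3a,4,5,8,8a-octahydroazulen-5-yl]-2-[(3S,5aR,6S,7R,9aR)-3-(tert-butyldimethylsilyloxy)-6,7-epoxy-2,2,5a,7-tetramethyldecahydro-1-benzoxepin-6-yl]ethene | CC1=CC[C@H]2[C@H](CC[C@]2(C)O[Si](CC)(CC)CC)C(C)(C)[C@@H]1/C=C/[C@]13[C@]2(C)CC[C@H](O[Si](C)(C)C(C)(C)C)C(C)(C)O[C@@H]2CC[C@@]1(C)O3 | intermediate
31 | (3S,5aS,6S,7R,9aR)-3-(tert-butyldimethylsilyloxy)-2,2,5a,7-tetramethyl-6-{(E)-2-[(1S,3aS,5R,8aS)-1,4,4,6-tetramethyl-1-(triethylsilyloxy)-1,2,3,3a,4,5,8,8a-octahydroazulen-5-yl]ethenyl}decahydro-1-benzoxepin-7-ol | CC1=CC[C@H]2[C@H](CC[C@]2(C)O[Si](CC)(CC)CC)C(C)(C)[C@@H]1/C=C/[C@H]1[C@]2(C)CC[C@H](O[Si](C)(C)C(C)(C)C)C(C)(C)O[C@@H]2CC[C@@]1(C)O | intermediate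
32 | (3S,5aS,6S,7R,9aR)-3-(tert-butyldimethylsilyloxy)-2,2,5a,7-tetramethyl-6-{2-[(1S,3aS,5R,8aS)-1,4,4,6-tetramethyl-1-(triethylsilyloxy)-1,2,3,3a,4,5,8,8a-octahydroazulen-5-yl]ethyl}decahydro-1-benzoxepin-7-ol | CC1=CC[C@H]2[C@H](CC[C@]2(C)O[Si](CC)(CC)CC)C(C)(C)[C@@H]1CC[C@H]1[C@]2(C)CC[C@H](O[Si](C)(C)C(C)(C)C)C(C)(C)O[C@@H]2CC[C@@]1(C)O | intermediate
33 | (3S,5aS,6S,7R,9aR)-6-{2-[(1S,3aS,5R,8aS)-1-hydroxy-1,4,4,6-tetramethyl-1,2,3,3a,4,5,8,8a-octahydroazulen-5-yl]ethyl}-2,2,5a,7-tetramethyldecahydro-1-benzoxepine-3,7-diol | CC1=CC[C@H]2[C@H](CC[C@]2(C)O)C(C)(C)[C@@H]1CC[C@H]1[C@]2(C)CC[C@H](O)C(C)(C)O[C@@H]2CC[C@@]1(C)O | target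

**Step count**
Total: 26 steps. Longest linear sequence: 16 steps (steps 11–22, then 23–26).

**Three steps most likely to fail**

Step 2. The hindered CMe2 terminus of the diene may react too slowly with the chiral Lewis acid complex, stop at a Mukaiyama–Michael stage, or give poor facial discrimination. Fallback (from 2, back to 4): diene 2 is combined with commercially available (R)-4-(tert-butyldimethylsilyloxy)cyclopent-2-en-1-one under achiral mixed Lewis-acid catalysis (AlBr3/AlMe3). The diene adds anti to the silyloxy group and gives (3R,3aS,7aS)-3,5-bis(tert-butyldimethylsilyloxy)-4,4-dimethyl-2,3,3a,4,7,7a-hexahydro-1H-inden-1-one F1. DBU eliminates silanol to the cyclopentenone (3aS,7aS)-5-(tert-butyldimethylsilyloxy)-4,4-dimethyl-3a,4,7,7a-tetrahydro-1H-inden-1-one F2. Conjugate reduction with [(Ph3P)CuH]6 then gives 4, with the absolute configuration taken from the chiral pool.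

Step 4. The carbene may also cyclopropanate the exocyclic alkene or rearrange by 1,2-hydride shift, and the cyclopropane epimer with chlorine exo may not open. Fallback (from 5, back to 7): dibromocarbene (CHBr3, KOtBu, pentane) adds to the silyl enol ether to give the dibromocyclopropane adduct of 5 across C5–C6 F3, in which one bromine is always endo. Warming opens it to (3aS,8aS)-6-bromo-4,4-dimethyl-1-methylidene-2,3,3a,4,8,8a-hexahydroazulen-5(1H)-one F4. Suzuki–Miyaura methylation (MeB(OH)2, Pd(dppf)Cl2, K2CO3, dioxane/H2O) gives 7.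

Step 24. β-Hydride elimination from the allylpalladium intermediate to a diene, hydride delivery to the distal allyl terminus, or loss of stereospecificity at the fully substituted C6 may intervene. Fallback (from 28, back to 31): NaAlH2(OCH2CH2OCH3)2 reduces epoxy alcohol 28 by alkoxide-directed hydride delivery to C6 with inversion, giving (3S,5aS,6R,7R,9aR)-3-(tert-butyldimethylsilyloxy)-6-(hydroxymethyl)-2,2,5a,7-tetramethyldecahydro-1-benzoxepin-7-ol F5. Selective oxidation of the primary alcohol (TEMPO, PhI(OAc)2) gives (3S,5aS,6S,7R,9aR)-3-(tert-butyldimethylsilyloxy)-7-hydroxy-2,2,5a,7-tetramethyldecahydro-1-benzoxepine-6-carbaldehyde F6. Julia–Kocienski olefination of F6 with sulfone 15 (KHMDS, DME, −60 °C) gives 31.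

**Further compounds**
F1 | step 2 | (3R,3aS,7aS)-3,5-bis(tert-butyldimethylsilyloxy)-4,4-dimethyl-2,3,3a,4,7,7a-hexahydro-1H-inden-1-one | CC(C)(C)[Si](C)(C)OC1=CC[C@H]2[C@H]([C@H](O[Si](C)(C)C(C)(C)C)CC2=O)C1(C)C
F2 | step 2 | (3aS,7aS)-5-(tert-butyldimethylsilyloxy)-4,4-dimethyl-3a,4,7,7a-tetrahydro-1H-inden-1-one | CC(C)(C)[Si](C)(C)OC1=CC[C@H]2[C@H](C=CC2=O)C1(C)C
F3 | step 4 | dibromocyclopropane adduct of 5 across C5–C6 | BrC1(Br)C2C[C@H]3[C@H](CCC3=C)C(C)(C)C12O[Si](C)(C)C(C)(C)C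
F4 | step 4 | (3aS,8aS)-6-bromo-4,4-dimethyl-1-methylidene-2,3,3a,4,8,8a-hexahydroazulen-5(1H)-one | BrC1=CC[C@H]2[C@H](CCC2=C)C(C)(C)C1=O
F5 | step 24 | (3S,5aS,6R,7R,9aR)-3-(tert-butyldimethylsilyloxy)-6-(hydroxymethyl)-2,2,5a,7-tetramethyldecahydro-1-benzoxepin-7-ol | OC[C@H]1[C@]2(C)CC[C@H](O[Si](C)(C)C(C)(C)C)C(C)(C)O[C@@H]2CC[C@@]1(C)O
F6 | step 24 | (3S,5aS,6S,7R,9aR)-3-(tert-butyldimethylsilyloxy)-7-hydroxy-2,2,5a,7-tetramethyldecahydro-1-benzoxepine-6-carbaldehyde | O=C[C@H]1[C@]2(C)CC[C@H](O[Si](C)(C)C(C)(C)C)C(C)(C)O[C@@H]2CC[C@@]1(C)O
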